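Time was what I had to turn into conversion, and I did it through the balance of substrate, the limiting reagent here.

| setting | zeta | alpha | epsilon | flask |
|---|---|---|---|---|
| substrate | 6.7 × 10⁻⁴ M | 0.0015 M | 0.0010 M | 0.0010 M |
| partner | 4 mM | 4 mM | 8 mM | 4.00 mM |
| remark | run made earlier | run made earlier | run made earlier |  |
| time |  |  |  | 6.0 min |

| run | time / min | target / % | side product / % |
|---|---|---|---|
| zeta | 1.00 | 43.4 | 1.2 |
| zeta | 2.00 | 68.7 | 2.0 |
| zeta | 3.00 | 81.2 | 1.9 |
| zeta | 4.00 | 88.0 | 2.0 |
| zeta | 5.00 | 92.1 | 1.7 |
| alpha | 0.417 | 19.7 | 0.3 |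
| alpha | 0.667 | 30.1 | 0.2 |
| alpha | 1.33 | 51.2 | 1.1 |
| alpha | 2.50 | 72.0 | 1.9 |
| alpha | 5.00 | 89.2 | 2.1 |
| epsilon | 0.417 | 35.4 | 1.2 |
| epsilon | 0.667 | 51.7 | 0.8 |
| epsilon | 1.33 | 77.0 | 1.3 |
| epsilon | 2.50 | 92.6 | 2.4 |
| epsilon | 5.00 | 96.8 | 2.6 |

(standard deviation of a reading: 0.3 percentage points)

- the numbers in the tables scatter with a standard deviation of 0.3 percentage points

- amount of target in the flask at 6.0 min, in percent of the substrate charged
- amount of side product in the flask at 6.0 min, in percent of the substrate charged

I called a the fraction of charged substrate found neither as target nor as side product, and b the fraction of partner left, taking one partner spent per substrate. If the rate is k times both concentrations, then ln(b/a) = k(B − A)t, with A and B the charges. The zeta run showed a = 16.9% at 3.00 min, and the alpha run 26.1% at 2.50 min. These gave k = 163 L mol⁻¹ min⁻¹ and 163 L mol⁻¹ min⁻¹, alike across two substrate charges. Their mean, 163 L mol⁻¹ min⁻¹, is the balance constant, and for the flask at 6.0 min it gave a = 4.04%.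

As a second way, without k, I interpolated by substrate charge between the zeta and alpha runs. Their leftovers at 5.00 min, 6.20% and 8.70%, and their tail decay constants, 0.501 min⁻¹ and 0.439 min⁻¹, carried on to 6.0 min, gave 4.47%. The ways parted by 0.43 points. I kept the first, because a scatter of 0.3 points weighs more on 6.20% than on 16.9%. Side product made 2.25% of target plus side product at the last readings, so I expected 2.16% of it and 93.8% of target.

The forecast gave 93.3% and 2.2%, saying “Side product tracks conversion”; its target stands below mine.

The flask gave 93.5% of target and 2.17% of side product, so a was 4.33%, of which 0.657% was decomposed reagent.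

    intermediate → target (k = 0.212 s⁻¹)
    intermediate → decomposed reagent (k = 0.00149 s⁻¹)
    substrate + partner ⇌ intermediate (K = 339 L mol⁻¹, k = 2.95 L mol⁻¹ s⁻¹)
    intermediate → side product (k = 0.00493 s⁻¹)

At 3.00 min the balance constant gives a = 18.4%, and the flask showed 18.5%.

For the neighbour flask, charged alike but read at 1.5 min, the balance constant gives a = 40.9%. That flask held 57.0% of target and 1.33% of side product, so a was 41.7%.

All runs are simulated for substances that don't exist; noise was put on by code.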